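Locants follow 2,3-dihydro-1,4-benzodioxine: O1–C2 (carries the 3,5-dioxygenated ring C)–C3 (carries the catechol ring B)–O4–C4a; benzo ring A carries the stilbene arm at C6, para to O1.
Cuts: the six O–H (as TBS ethers), then the stilbene C=C at C6 (Horner–Wadsworth–Emmons), then O4–C4a and C2–C3 together, then the O1–CH2 bond of the remaining aryl benzyl ether (Mitsunobu).
Enabling feature: C2–H is benzylic to ring C and α to O1, so it can be lithiated. C3–O4 is a latent aldehyde C=O. C4a is ortho to the O1-bearing C8a, so a fluorine placed there becomes a C4a≡C5 aryne that the new alkoxide O4 reaches through a six-membered ring.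
Forward: all four benzene rings are bought. Ether 8 and aldehyde 10 are joined, and the dioxane ring, the only ring made, closes in the same flask (step 8). The acetal helper is then removed, the stilbene arm attached and the silyl groups taken off.
Stereochemistry: C2 comes from a chiral bis(oxazoline) ligand on lithium and C3 from erythro-selective addition to the aldehyde. Closure at the aryl carbon touches neither centre, so erythro becomes cis (2S,3R). The E alkene comes from the phosphonate olefination.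

Key step: step 8

TBS = tert-butyldimethylsilyl; TBSO = tert-butyldimethylsilyloxy.
Assumption: the sense of induction of the bis(oxazoline) ligand on this ether is not known in advance. The ligand, from valinol, would be used as whichever enantiomer is found to deliver 15.

Step 1
Reactants: 1 3,5-dihydroxybenzaldehyde
Product: 2 3,5-bis(TBSO)benzaldehyde
Conditions: TBSCl (2.4 equiv), imidazole (5 equiv), DMF, 0 °C → rt
Reagents that add atoms: tert-butyldimethylsilyl chloride, CC(C)(C)[Si](C)(C)Cl
Why: Imidazole-promoted silylation of phenols is routine, leaves the formyl group alone and installs groups that later leave under buffered fluoride.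

Step 2
Reactants: 2 3,5-bis(TBSO)benzaldehyde
Product: 3 [3,5-bis(TBSO)phenyl]methanol
Conditions: NaBH4, THF–MeOH, 0 °C
Reagents that add atoms: none
Why: Borohydride reduction of an aromatic aldehyde is fast at 0 °C and aryl silyl ethers survive the short contact.

Step 3
Reactants: 3 [3,5-bis(TBSO)phenyl]methanol
Product: 4 3,5-bis(TBSO)benzyl bromide
Conditions: CBr4, PPh3, CH2Cl2, 0 °C
Reagents that add atoms: carbon tetrabromide, BrC(Br)(Br)Br
Why: The Appel reaction converts a primary benzylic alcohol into the bromide under neutral conditions that spare aryl silyl ethers.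

Step 4
Reactants: 4 3,5-bis(TBSO)benzyl bromide
Product: 5 diethyl [3,5-bis(TBSO)benzyl]phosphonate
Conditions: P(OEt)3 (neat), 130 °C
Reagents that add atoms: triethyl phosphite, CCOP(OCC)OCC
Why: The Michaelis–Arbuzov reaction of a primary benzylic bromide with neat phosphite is reliable and needs no base or acid.

Step 5
Reactants: 3 [3,5-bis(TBSO)phenyl]methanol; 6 3-fluoro-4-hydroxybenzaldehyde
Product: 7 4-{[3,5-bis(TBSO)benzyl]oxy}-3-fluorobenzaldehyde
Conditions: PPh3, DIAD, THF, 0 °C → rt
Reagents that add atoms: none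
Why: The Mitsunobu reaction alkylates the acidic phenol 6 with the primary benzylic alcohol 3 under neutral conditions, which avoids the carbonate bases that strip aryl silyl ethers.

Step 6
Reactants: 7 4-{[3,5-bis(TBSO)benzyl]oxy}-3-fluorobenzaldehyde
Product: 8 1-{[3,5-bis(TBSO)benzyl]oxy}-4-(dimethoxymethyl)-2-fluorobenzene
Conditions: HC(OMe)3, PPTS (cat.), MeOH, rt; Et3N quench
Reagents that add atoms: trimethyl orthoformate, COC(OC)OC
Why: Acid-catalysed acetalisation driven by the orthoformate masks the formyl group against organolithiums and takes away the acceptor para to the ether oxygen.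

Step 7
Reactants: 9 3,4-dihydroxybenzaldehyde
Product: 10 3,4-bis(TBSO)benzaldehyde
Conditions: TBSCl (2.4 equiv), imidazole (5 equiv), DMF, 0 °C → rt
Reagents that add atoms: tert-butyldimethylsilyl chloride, CC(C)(C)[Si](C)(C)Cl
Why: Imidazole-promoted silylation protects both catechol hydroxyls and gives a non-enolisable aldehyde that tolerates organolithium addition at its carbonyl group only.

Step 8
Reactants: 8 1-{[3,5-bis(TBSO)benzyl]oxy}-4-(dimethoxymethyl)-2-fluorobenzene; 10 3,4-bis(TBSO)benzaldehyde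
Product: 15 (2S,3R)-3-[3,4-bis(TBSO)phenyl]-2-[3,5-bis(TBSO)phenyl]-6-(dimethoxymethyl)-2,3-dihydro-1,4-benzodioxine (cis), via lithiated ether 11 (not isolated), via erythro lithium alkoxide 12 (not isolated), via aryne alkoxide 13 (not isolated), via C5 aryllithium 14 (not isolated)
Conditions: t-BuLi (1.1 equiv), 3,3-bis(4-isopropyl-4,5-dihydrooxazol-2-yl)pentane (1.2 equiv, using the enantiomer that gives 15), hexane–Et2O, −78 °C; 10 (1.0 equiv), −78 °C; lithium 2,2,6,6-tetramethylpiperidide (LiTMP, 2.5 equiv, from 2,2,6,6-tetramethylpiperidine and n-BuLi) in THF, −78 → 0 °C; aq NH4Cl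
Reagents that add atoms: none
Why: Proposed new method: t-BuLi bound to the bis(oxazoline) removes one of the two benzylic protons of 8 that lie α to the aryloxy oxygen, lithio ether 11 adds to the C=O of 10 (C2–C3 bond) to give alkoxide 12, LiTMP then lithiates the ring A C–H between fluorine and the acetal, LiF is lost, and the alkoxide oxygen of aryne 13 adds to the aryne carbon next to the ether-bearing carbon (O4–C4a bond) to give aryllithium 14, which the quench protonates. The closest known reaction types are the α-lithiation of aryl benzyl ethers with t-BuLi followed by carbonyl trapping, the bis(oxazoline)-mediated enantioselective lithiation–substitution of benzyl ethers, and the anionic benzyne cyclisation of 2-fluorophenyl ethers that carry a tethered nucleophile; new are their union in one flask and an alkoxide born in the flask as the aryne trap. The 1,4-dioxane ring closes by 6-exo-dig attack of oxygen on the in-plane π bond of the aryne, and attack at the other aryne carbon is geometrically impossible because it would need a meta bridge. C2 is controlled by the ligand, since the epimeric complexes of configurationally labile 11 interconvert at −78 °C and the favoured one should react with retention, and C3 is controlled by relative topicity, since lithium saturated by the bidentate ligand and the aldehyde cannot chelate the ether oxygen or fluorine, so the staggered transition state with the two aryl groups anti and the two C–O dipoles anti leads to the erythro (1R,2S) alkoxide. The aryl C–O closure touches neither centre, so erythro is carried over into the less stable cis (2S,3R) ring, which an equilibrating closure at a benzylic carbon would not give. The step needs benzylic instead of ring lithiation, no [1,2]-Wittig shift and no exchange of the two ring oxygens, and these are secured by bulky silyl ethers that are poor directing groups and shield ring C, by the C–F bond that resists exchange with t-BuLi, by holding −78 °C until the aldehyde is consumed, and by the acetal, which unlike a formyl group para to the ether oxygen cannot promote a Smiles migration.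

Step 9
Reactants: 15 (2S,3R)-cis-benzodioxane dimethyl acetal
Product: 16 (2S,3R)-3-[3,4-bis(TBSO)phenyl]-2-[3,5-bis(TBSO)phenyl]-2,3-dihydro-1,4-benzodioxine-6-carbaldehyde
Conditions: PPTS (cat.), acetone–H2O, rt
Reagents that add atoms: water, O
Why: Hydrolysis of an aromatic dimethyl acetal needs only a weak acid, under which aryl silyl ethers hold and the benzylic C3–O4 bond next to the silylated ring B does not ionise, so the cis configuration stays.

Step 10
Reactants: 16 (2S,3R)-cis-benzodioxane-6-carbaldehyde; 5 diethyl [3,5-bis(TBSO)benzyl]phosphonate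
Product: 18 (2S,3R)-3-[3,4-bis(TBSO)phenyl]-2-[3,5-bis(TBSO)phenyl]-6-{(E)-2-[3,5-bis(TBSO)phenyl]ethenyl}-2,3-dihydro-1,4-benzodioxine, via potassium phosphonate carbanion 17 (not isolated)
Conditions: 5, KN(SiMe3)2 (1.1 equiv), THF, −78 °C; 16, −78 °C → rt
Reagents that add atoms: none
Why: The Horner–Wadsworth–Emmons reaction of a benzylic phosphonate carbanion with an aromatic aldehyde gives the E stilbene, and the non-nucleophilic amide base leaves silicon and both ring stereocentres alone.

Step 11
Reactants: 18 hexa-TBS ether of the target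
Product: 19 (2S,3R)-3-(3,4-dihydroxyphenyl)-2-(3,5-dihydroxyphenyl)-6-[(E)-2-(3,5-dihydroxyphenyl)ethenyl]-2,3-dihydro-1,4-benzodioxine (CNP0283264.2)
Conditions: Bu4NF (7 equiv), AcOH (7 equiv), THF, 0 °C, argon; pH 6 phosphate buffer work-up
Reagents that add atoms: none
Why: Fluoride cleaves aryl silyl ethers quickly at 0 °C, and the acetic acid buffer keeps the freed 4-hydroxyl of ring B protonated, so that no para-quinone methide can open the C3–O4 bond and epimerise the cis ring.

Compound list
1 | 3,5-dihydroxybenzaldehyde | O=Cc1cc(O)cc(O)c1 | starting material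
2 | 3,5-bis(TBSO)benzaldehyde | O=Cc1cc(O[Si](C)(C)C(C)(C)C)cc(O[Si](C)(C)C(C)(C)C)c1 | intermediate
3 | [3,5-bis(TBSO)phenyl]methanol | OCc1cc(O[Si](C)(C)C(C)(C)C)cc(O[Si](C)(C)C(C)(C)C)c1 | intermediate
4 | 3,5-bis(TBSO)benzyl bromide | BrCc1cc(O[Si](C)(C)C(C)(C)C)cc(O[Si](C)(C)C(C)(C)C)c1 | intermediate
5 | diethyl [3,5-bis(TBSO)benzyl]phosphonate | CCOP(=O)(Cc1cc(O[Si](C)(C)C(C)(C)C)cc(O[Si](C)(C)C(C)(C)C)c1)OCC | intermediate
6 | 3-fluoro-4-hydroxybenzaldehyde | O=Cc1ccc(O)c(F)c1 | starting material
7 | 4-{[3,5-bis(TBSO)benzyl]oxy}-3-fluorobenzaldehyde | O=Cc1ccc(OCc2cc(O[Si](C)(C)C(C)(C)C)cc(O[Si](C)(C)C(C)(C)C)c2)c(F)c1 | intermediate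
8 | 1-{[3,5-bis(TBSO)benzyl]oxy}-4-(dimethoxymethyl)-2-fluorobenzene | COC(OC)c1ccc(OCc2cc(O[Si](C)(C)C(C)(C)C)cc(O[Si](C)(C)C(C)(C)C)c2)c(F)c1 | intermediate
9 | 3,4-dihydroxybenzaldehyde | O=Cc1ccc(O)c(O)c1 | starting material
10 | 3,4-bis(TBSO)benzaldehyde | O=Cc1ccc(O[Si](C)(C)C(C)(C)C)c(O[Si](C)(C)C(C)(C)C)c1 | intermediate
11 | (R)-α-lithio derivative of 8, reacting epimer of its bis(oxazoline) complex (ligand not drawn) | [Li][C@H](c1cc(O[Si](C)(C)C(C)(C)C)cc(O[Si](C)(C)C(C)(C)C)c1)Oc1ccc(C(OC)OC)cc1F | intermediate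
12 | lithium (1R,2S)-1-[3,4-bis(TBSO)phenyl]-2-[3,5-bis(TBSO)phenyl]-2-[4-(dimethoxymethyl)-2-fluorophenoxy]ethan-1-olate (erythro) | [Li]O[C@H](c1ccc(O[Si](C)(C)C(C)(C)C)c(O[Si](C)(C)C(C)(C)C)c1)[C@H](c1cc(O[Si](C)(C)C(C)(C)C)cc(O[Si](C)(C)C(C)(C)C)c1)Oc1ccc(C(OC)OC)cc1F | intermediate
13 | aryne derived from 12 by loss of HF across the fluorine-bearing carbon and its C–H neighbour | [Li]O[C@H](c1ccc(O[Si](C)(C)C(C)(C)C)c(O[Si](C)(C)C(C)(C)C)c1)[C@H](c1cc(O[Si](C)(C)C(C)(C)C)cc(O[Si](C)(C)C(C)(C)C)c1)OC1=CC=C(C(OC)OC)C#C1 | intermediate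
14 | 5-lithio derivative of 15 | COC(OC)c1ccc2c(c1[Li])O[C@H](c1ccc(O[Si](C)(C)C(C)(C)C)c(O[Si](C)(C)C(C)(C)C)c1)[C@H](c1cc(O[Si](C)(C)C(C)(C)C)cc(O[Si](C)(C)C(C)(C)C)c1)O2 | intermediate
15 | (2S,3R)-3-[3,4-bis(TBSO)phenyl]-2-[3,5-bis(TBSO)phenyl]-6-(dimethoxymethyl)-2,3-dihydro-1,4-benzodioxine | COC(OC)c1ccc2c(c1)O[C@H](c1ccc(O[Si](C)(C)C(C)(C)C)c(O[Si](C)(C)C(C)(C)C)c1)[C@H](c1cc(O[Si](C)(C)C(C)(C)C)cc(O[Si](C)(C)C(C)(C)C)c1)O2 | intermediate
16 | (2S,3R)-3-[3,4-bis(TBSO)phenyl]-2-[3,5-bis(TBSO)phenyl]-2,3-dihydro-1,4-benzodioxine-6-carbaldehyde | O=Cc1ccc2c(c1)O[C@H](c1ccc(O[Si](C)(C)C(C)(C)C)c(O[Si](C)(C)C(C)(C)C)c1)[C@H](c1cc(O[Si](C)(C)C(C)(C)C)cc(O[Si](C)(C)C(C)(C)C)c1)O2 | intermediate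
17 | potassium salt of the benzylic carbanion of 5 | CCOP(=O)(OCC)[CH-]c1cc(O[Si](C)(C)C(C)(C)C)cc(O[Si](C)(C)C(C)(C)C)c1.[K+] | intermediate
18 | (2S,3R)-3-[3,4-bis(TBSO)phenyl]-2-[3,5-bis(TBSO)phenyl]-6-{(E)-2-[3,5-bis(TBSO)phenyl]ethenyl}-2,3-dihydro-1,4-benzodioxine | CC(C)(C)[Si](C)(C)Oc1cc(O[Si](C)(C)C(C)(C)C)cc(/C=C/c2ccc3c(c2)O[C@H](c2ccc(O[Si](C)(C)C(C)(C)C)c(O[Si](C)(C)C(C)(C)C)c2)[C@H](c2cc(O[Si](C)(C)C(C)(C)C)cc(O[Si](C)(C)C(C)(C)C)c2)O3)c1 | intermediate
19 | (2S,3R)-3-(3,4-dihydroxyphenyl)-2-(3,5-dihydroxyphenyl)-6-[(E)-2-(3,5-dihydroxyphenyl)ethenyl]-2,3-dihydro-1,4-benzodioxine | Oc1cc(O)cc(/C=C/c2ccc3c(c2)O[C@H](c2ccc(O)c(O)c2)[C@H](c2cc(O)cc(O)c2)O3)c1 | target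

Total steps: 11. Longest linear sequence: 8 steps (1, 2, 5, 6, 8, 9, 10, 11).

Steps most likely to fail

Step 8 (labelled step).
- What may go wrong:
  - Lithiation of ring A next to fluorine may compete with the benzylic position.
  - Facial discrimination at C2 or C3 may be weak.
  - A [1,2]-Wittig shift may set in on warming.
  - The amine may capture the aryne before the alkoxide closes.
  - Excess amide base may deprotonate the product at a benzylic position, with ring opening.
- The fallback uses known chemistry, sets out from 10 and 5 and comes back at 16. Horner–Wadsworth–Emmons coupling of 10 with 5 (KN(SiMe3)2, THF) gives (E)-3,3',4,5'-tetrakis(TBSO)stilbene F1. Shi epoxidation with the L-fructose-derived ketone (KHSO5, K2CO3 buffer, MeCN–dimethoxymethane–water, 0 °C) gives the (2S,3S)-trans-epoxide F2. The potassium phenoxide of commercial 4-fluoro-3-hydroxybenzaldehyde (O=Cc1ccc(F)c(O)c1) opens F2 by SN2 attack with inversion at the benzylic carbon of ring B, which the para silyloxy group activates, and gives the erythro aryloxy alcohol F3. KN(SiMe3)2 in THF then closes O1–C8a by SNAr at the fluoride para to the formyl group. This should give 16 with the same regiochemistry and the cis (2S,3R) configuration.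

Step 11.
- What may go wrong: once the 4-hydroxyl of ring B is free, any phenoxide can expel O4 from C3 through a para-quinone methide, and re-closure would drift to the trans ring. The free catechol can also oxidise in air.
- The fallback sets out from 18 and comes back at 19. Treatment with CsF and Ac2O in MeCN (0 °C → rt) acetylates each phenoxide as it is released, so none persists, and gives the hexaacetate F4, which can be purified on silica. Neutral alcoholysis with a hydrolase (Candida antarctica lipase B, n-BuOH, t-BuOMe, 40 °C) then frees the six phenols without base or acid.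

Step 10.
- What may go wrong: the basic phosphonate carbanion may strip aryl silyl groups, elimination of the adduct may be slow, and control of the alkene geometry may be incomplete.
- The fallback sets out from 16 and comes back at 18. Wittig methylenation (Ph3PCH3Br, KN(SiMe3)2, THF, 0 °C) gives the 6-vinyl benzodioxane F5. Commercial 5-iodobenzene-1,3-diol (Oc1cc(O)cc(I)c1) is silylated (TBSCl, imidazole, DMF) to 1-iodo-3,5-bis(TBSO)benzene F6. A Mizoroki–Heck reaction of F5 with F6 (Pd(OAc)2, P(o-tol)3, Et3N, MeCN, 80 °C) forms the E stilbene 18 without any carbanion.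

Further compounds
F1 | step 8 | (E)-3,3',4,5'-tetrakis(TBSO)stilbene | CC(C)(C)[Si](C)(C)Oc1cc(O[Si](C)(C)C(C)(C)C)cc(/C=C/c2ccc(O[Si](C)(C)C(C)(C)C)c(O[Si](C)(C)C(C)(C)C)c2)c1
F2 | step 8 | (2S,3S)-2-[3,4-bis(TBSO)phenyl]-3-[3,5-bis(TBSO)phenyl]oxirane | O1[C@@H](c2ccc(O[Si](C)(C)C(C)(C)C)c(O[Si](C)(C)C(C)(C)C)c2)[C@@H]1c3cc(O[Si](C)(C)C(C)(C)C)cc(O[Si](C)(C)C(C)(C)C)c3
F3 | step 8 | 3-{(1R,2S)-1-[3,4-bis(TBSO)phenyl]-2-[3,5-bis(TBSO)phenyl]-2-hydroxyethoxy}-4-fluorobenzaldehyde | O=Cc1ccc(F)c(c1)O[C@H](c1ccc(O[Si](C)(C)C(C)(C)C)c(O[Si](C)(C)C(C)(C)C)c1)[C@H](c1cc(O[Si](C)(C)C(C)(C)C)cc(O[Si](C)(C)C(C)(C)C)c1)O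
F4 | step 11 | hexaacetate of 19 | CC(=O)Oc1cc(OC(C)=O)cc(/C=C/c2ccc3c(c2)O[C@H](c2ccc(OC(C)=O)c(OC(C)=O)c2)[C@H](c2cc(OC(C)=O)cc(OC(C)=O)c2)O3)c1
F5 | step 10 | (2S,3R)-3-[3,4-bis(TBSO)phenyl]-2-[3,5-bis(TBSO)phenyl]-6-ethenyl-2,3-dihydro-1,4-benzodioxine | C=Cc1ccc2c(c1)O[C@H](c1ccc(O[Si](C)(C)C(C)(C)C)c(O[Si](C)(C)C(C)(C)C)c1)[C@H](c1cc(O[Si](C)(C)C(C)(C)C)cc(O[Si](C)(C)C(C)(C)C)c1)O2
F6 | step 10 | 1-iodo-3,5-bis(TBSO)benzene | CC(C)(C)[Si](C)(C)Oc1cc(I)cc(O[Si](C)(C)C(C)(C)C)c1
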